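**Retrosynthetic overview**
- The target is a meta-depside: a haematommoyl ring A esterified to O5 of a fully substituted β-orcinol-type ring B.
- Last disconnection: the ring A formyl group, installed by C3 formylation of the orsellinate depside (ring B has no free C–H).
- Key disconnection: ring A itself is opened to a linear triketide. A diketo-dioxinone releases an acylketene, the ring B phenol captures it, and aldol aromatisation closes ring A on the ester, so no benzoic acid + phenol coupling is used.
- Ring B triol comes from atraric acid by C5 formylation and Dakin oxidation; the diketo-dioxinone comes from 2,2,6-trimethyl-4H-1,3-dioxin-4-one by two C-acylations.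
- Ring order: ring B is bought aromatic; ring A is the only ring formed (step 5) and is formylated last.

Assumption: the target has no stereocentre or other stereogenic element, so the SMILES describes one achiral compound and no enantiocontrol is required.

**Step 1**
Reactants: 1 methyl 2,4-dihydroxy-3,6-dimethylbenzoate (atraric acid)
Product: 3 methyl 5-formyl-2,4-dihydroxy-3,6-dimethylbenzoate, via α-chloro ether 2 (not isolated)
Conditions: Cl2CHOMe (1.5 equiv), TiCl4 (3 equiv), CH2Cl2, −10 → 0 °C, 2 h; then 1 M aq. HCl, rt
Reagents that add atoms: dichloromethyl methyl ether ClC(Cl)OC; water O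
Why: Rieche formylation at C5, the only free ring position (ortho to O4, para to O2), followed by hydrolysis of the chloro(methoxy)methyl intermediate to the aldehyde; no stereocentre is formed.

**Step 2**
Reactants: 3 methyl 5-formyl-2,4-dihydroxy-3,6-dimethylbenzoate
Product: 5 methyl 2,4,5-trihydroxy-3,6-dimethylbenzoate, via aryl formate 4 (not isolated)
Conditions: 30% aq. H2O2 (1.1 equiv), H2SO4 (cat.), degassed MeOH, 0 °C → rt, N2; crude triol kept under N2 and used at once
Reagents that add atoms: hydrogen peroxide OO
Why: Acid-catalysed Dakin oxidation: the aldehyde is ortho and para to hydroxyl groups, so the aryl group migrates in the peroxide adduct, and the formate is methanolysed in the same pot; acidic medium limits over-oxidation of the hydroxyhydroquinone.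

**Step 3**
Reactants: 6 2,2,6-trimethyl-4H-1,3-dioxin-4-one
Product: 7 2,2-dimethyl-6-(2-oxopropyl)-4H-1,3-dioxin-4-one
Conditions: 6 (2.0 equiv), LiN(SiMe3)2 (2.0 equiv), THF, −78 °C; AcCl (1.0 equiv), −78 °C, 1 h; 1 M aq. HCl
Reagents that add atoms: acetyl chloride CC(Cl)=O
Why: Vinylogous Claisen-type C-acylation: the lithium dienolate of the dioxinone reacts at its γ-carbon (the 6-methyl group) with the acid chloride, and the second equivalent of dienolate absorbs the more acidic product proton.

**Step 4**
Reactants: 7 2,2-dimethyl-6-(2-oxopropyl)-4H-1,3-dioxin-4-one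
Product: 8 6-(2,4-dioxopentyl)-2,2-dimethyl-4H-1,3-dioxin-4-one
Conditions: LiN(iPr)2 (2.2 equiv), THF, −78 °C, 45 min; MeC(O)N(OMe)Me (1.1 equiv), −78 → −20 °C; 1 M aq. HCl
Reagents that add atoms: N-methoxy-N-methylacetamide CC(=O)N(C)OC
Why: Dianion Claisen condensation: the second deprotonation gives the more reactive terminal methyl carbanion, which is acylated by the Weinreb amide through a stable chelated tetrahedral intermediate that prevents over-reaction.

**Step 5**
Reactants: 5 methyl 2,4,5-trihydroxy-3,6-dimethylbenzoate; 8 6-(2,4-dioxopentyl)-2,2-dimethyl-4H-1,3-dioxin-4-one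
Product: 11 methyl 5-[(2,4-dihydroxy-6-methylbenzoyl)oxy]-2,4-dihydroxy-3,6-dimethylbenzoate, via acylketene 9 (not isolated), via triketo aryl ester 10 (not isolated)
Conditions: 5 (1.0 equiv), 8 (1.4 equiv), degassed PhMe, 110 °C, 1.5 h, N2 sweep to remove acetone; cool to 0 °C, Et3N (0.5 equiv), CH2Cl2, 0 °C → rt, 4 h; dilute aq. HCl wash
Reagents that add atoms: none
Why: Proposed new method: thermal retro-[4+2] of dioxinone 8 expels acetone to give acylketene 9, whose capture by a phenol O–H is known from acetoacetylation of phenols with trimethyldioxinone; the neutral 5-OH of 5 is the most nucleophilic hydroxyl (meta to the ester and para to O2, whereas 2-OH is chelated to the ester and 4-OH is its vinylogous acid), the 5-O-acyl isomer is also the thermodynamic one under amine-mediated 1,2-acyl shift, the fully substituted ring B cannot undergo Pechmann or Fries side reactions, and Et3N then triggers the C2-to-C7 intramolecular aldol condensation and dehydration of 10 that aromatises ring A; the closest known reaction type is the one-pot diketo-dioxinone thermolysis, alcohol capture and aldol aromatisation used for resorcylate esters of aliphatic alcohols (biomimetic polyketide cyclisation), here extended to a phenol nucleophile and an aryl triketo-ester.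

**Step 6**
Reactants: 11 methyl 5-[(2,4-dihydroxy-6-methylbenzoyl)oxy]-2,4-dihydroxy-3,6-dimethylbenzoate
Product: 13 methyl 5-[(3-formyl-2,4-dihydroxy-6-methylbenzoyl)oxy]-2,4-dihydroxy-3,6-dimethylbenzoate, via α-chloro ether 12 (not isolated)
Conditions: Cl2CHOMe (1.3 equiv), TiCl4 (5 equiv), CH2Cl2, −20 → 0 °C, 2 h; then 1 M aq. HCl, rt
Reagents that add atoms: dichloromethyl methyl ether ClC(Cl)OC; water O
Why: Rieche formylation: ring B has no C–H, and on ring A the ester/2-OH chelate directs the electrophile to C3 between the two hydroxyls, the same selectivity by which orsellinate esters give haematommate esters, while the hindered diaryl ester survives TiCl4 at or below 0 °C; no stereocentre is formed.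

**Compound list**
1 | methyl 2,4-dihydroxy-3,6-dimethylbenzoate (atraric acid), achiral | COC(=O)c1c(C)cc(O)c(C)c1O | starting material
2 | methyl 5-[chloro(methoxy)methyl]-2,4-dihydroxy-3,6-dimethylbenzoate (racemic, transient, titanium-bound in the flask) | COC(Cl)c1c(C)c(C(=O)OC)c(O)c(C)c1O | intermediate
3 | methyl 5-formyl-2,4-dihydroxy-3,6-dimethylbenzoate, achiral | COC(=O)c1c(C)c(C=O)c(O)c(C)c1O | intermediate
4 | methyl 5-(formyloxy)-2,4-dihydroxy-3,6-dimethylbenzoate, achiral | COC(=O)c1c(C)c(OC=O)c(O)c(C)c1O | intermediate
5 | methyl 2,4,5-trihydroxy-3,6-dimethylbenzoate, achiral | COC(=O)c1c(C)c(O)c(O)c(C)c1O | intermediate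
6 | 2,2,6-trimethyl-4H-1,3-dioxin-4-one, achiral | CC1=CC(=O)OC(C)(C)O1 | starting material
7 | 2,2-dimethyl-6-(2-oxopropyl)-4H-1,3-dioxin-4-one, achiral | CC(=O)CC1=CC(=O)OC(C)(C)O1 | intermediate
8 | 6-(2,4-dioxopentyl)-2,2-dimethyl-4H-1,3-dioxin-4-one, achiral (largely enolised) | CC(=O)CC(=O)CC1=CC(=O)OC(C)(C)O1 | intermediate
9 | oct-1-ene-1,3,5,7-tetraone (acylketene), achiral | CC(=O)CC(=O)CC(=O)C=C=O | intermediate
10 | methyl 2,4-dihydroxy-3,6-dimethyl-5-[(3,5,7-trioxooctanoyl)oxy]benzoate, achiral | COC(=O)c1c(C)c(OC(=O)CC(=O)CC(=O)CC(C)=O)c(O)c(C)c1O | intermediate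
11 | methyl 5-[(2,4-dihydroxy-6-methylbenzoyl)oxy]-2,4-dihydroxy-3,6-dimethylbenzoate, achiral | COC(=O)c1c(C)c(OC(=O)c2c(C)cc(O)cc2O)c(O)c(C)c1O | intermediate
12 | methyl 5-({3-[chloro(methoxy)methyl]-2,4-dihydroxy-6-methylbenzoyl}oxy)-2,4-dihydroxy-3,6-dimethylbenzoate (racemic, transient) | COC(=O)c1c(C)c(OC(=O)c2c(C)cc(O)c(C(Cl)OC)c2O)c(O)c(C)c1O | intermediate
13 | methyl 5-[(3-formyl-2,4-dihydroxy-6-methylbenzoyl)oxy]-2,4-dihydroxy-3,6-dimethylbenzoate (CNP0235245.0), achiral | COC(=O)c1c(C)c(OC(=O)c2c(C)cc(O)c(C=O)c2O)c(O)c(C)c1O | target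

**Route summary**
Total step count: 6. Longest linear sequence: 4 steps (1 → 3 → 5 → 11 → 13, or 6 → 7 → 8 → 11 → 13).

**Three steps most likely to fail**

Step 5 is the riskiest. The hindered, weakly nucleophilic phenol may lose to internal capture of the acylketene by its own enol (pyranone formation), and the triketo aryl ester 10 may lactonise with expulsion of 5 instead of closing by aldol. The fallback sets out from 8 and comes back at 11, and it reverses the order of events so that no aryl triketo-ester is ever formed. Treating 8 with Et3N in CH2Cl2 at rt closes ring A with the dioxinone still in place, giving 7-hydroxy-2,2,5-trimethyl-4H-1,3-benzodioxin-4-one F1. Irradiating F1 at 300 nm in degassed CH2Cl2 with 5 (2 equiv) expels acetone and generates the quinoketene 3-hydroxy-5-methyl-6-(oxomethylidene)cyclohexa-2,4-dien-1-one F2. Its capture by the 5-OH of 5 gives 11.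

Step 6 may give the C5-formyl isomer or a mixture, since both ring A positions are activated. The fallback sets out from 11 and comes back at 13, and it replaces Lewis-acid formylation by halogenation and carbonylation. Iodination under phenoxide conditions (I2, NaHCO3, THF/H2O, 0 °C) goes to the carbon between the two oxygens in resorcinols. It gives methyl 5-[(2,4-dihydroxy-3-iodo-6-methylbenzoyl)oxy]-2,4-dihydroxy-3,6-dimethylbenzoate F3, whose regiochemistry can be confirmed by NOE between the remaining aryl H and the 6-methyl group. Reductive carbonylation (PdCl2(PPh3)2, CO 1 atm, HCO2Na, DMF, 80 °C) then converts the C–I bond into the aldehyde of 13.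

Step 2 may suffer from over-oxidation of the hydroxyhydroquinone 5 by H2O2 or air during oxidation and isolation. The fallback sets out from 1 and comes back at 5, replacing steps 1 and 2 by a detour through the quinone oxidation state. Teuber oxidation of 1 with K2[ON(SO3)2] in KH2PO4-buffered aqueous acetone oxygenates the only free position, C5. It gives the bench-stable hydroxyquinone methyl 4-hydroxy-2,5-dimethyl-3,6-dioxocyclohexa-1,4-diene-1-carboxylate F4, which can be stored. Reduction with aqueous Na2S2O4 (EtOAc/H2O, N2) immediately before step 5 delivers 5.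

**Further compounds**
F1 | step 5 | 7-hydroxy-2,2,5-trimethyl-4H-1,3-benzodioxin-4-one | CC1(C)OC(=O)c2c(C)cc(O)cc2O1
F2 | step 5 | 3-hydroxy-5-methyl-6-(oxomethylidene)cyclohexa-2,4-dien-1-one | O=C=C1C(C)=CC(O)=CC1=O
F3 | step 6 | methyl 5-[(2,4-dihydroxy-3-iodo-6-methylbenzoyl)oxy]-2,4-dihydroxy-3,6-dimethylbenzoate | COC(=O)c1c(C)c(OC(=O)c2c(C)cc(O)c(I)c2O)c(O)c(C)c1O
F4 | step 2 | methyl 4-hydroxy-2,5-dimethyl-3,6-dioxocyclohexa-1,4-diene-1-carboxylate | COC(=O)C1=C(C)C(=O)C(O)=C(C)C1=O
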